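**Retrosynthetic overview**
1. The target is a (1(10)Z,4E)-germacra-1(10),4,11(13)-trien-12,6-olide with 2-OH, 8-O-angeloyl and 9-OAc. The end game is C2 silyl ether cleavage ⇐ C9 acetylation ⇐ Felkin–Anh (Luche) reduction of a C9 ketone ⇐ oxidation of the ring-closure product.
2. Key disconnection C9–C10: C9 is a secondary allylic carbinol carbon bonded to C10 of the Z-trisubstituted C1=C10 olefin inside the ten-membered ring A, so the bond opens to a C9 aldehyde and a (Z)-C10 alkenyl iodide. The cis placing of C2 and C10–I on that olefin, the E-C4=C5 olefin and the trans-fused lactone ring B fold the seco-chain for an intramolecular Nozaki–Hiyama–Kishi closure.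
3. C7–C8: a zinc Barbier reaction of a 3-(bromomethyl)butenolide with a silyloxyacetaldehyde sets C7 and C8 from C6 and unveils the α-methylene lactone; the angelate is put on O8 before ring closure.
4. Butenolide (ring B): ring-closing metathesis of the 2-(bromomethyl)acrylate of a C6 carbinol, itself from asymmetric vinylation of a C1–C6 enal. The enal comes from an asymmetric vinylogous Mukaiyama aldol (C2) and NaAlH2(OCH2CH2OMe)2/I2 (Z-alkenyl iodide).
5. Ring order: lactone ring B first (step 8), ten-membered carbocycle ring A second (step 13).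

Key step: step 13

Remark: C1–C15 are the germacrane locants of the target (O6 lactone, O8 angelate, O9 acetate, O2 hydroxyl); for the two catalyst-controlled steps (2 and 6) the catalyst antipode meant is the one that gives the drawn configuration.

Step 1
Reactants: 1 methyl 3-methylbut-2-enoate
Product: 3 tert-butyl[(1-methoxy-3-methylbuta-1,3-dien-1-yl)oxy]dimethylsilane, via lithium dienolate 2 (not isolated)
Conditions: LiN(i-Pr)2, THF, −78 °C; then TBSCl, DMPU, −78 °C to 23 °C
Reagents that add atoms: tert-butyl(chloro)dimethylsilane, CC(C)(C)[Si](C)(C)Cl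
Why: Kinetic γ-deprotonation of the senecioate gives the extended lithium dienolate, which is silylated on oxygen (silyl ketene acetal formation) to the dienolate needed for a vinylogous Mukaiyama aldol, with no stereocenter formed and the ketene acetal geometry of no consequence.

Step 2
Reactants: 3 tert-butyl[(1-methoxy-3-methylbuta-1,3-dien-1-yl)oxy]dimethylsilane; 4 but-2-ynal
Product: 5 methyl (2E,5S)-5-hydroxy-3-methyloct-2-en-6-ynoate
Conditions: SiCl4, (S,S)-binaphthyldiamine-derived bisphosphoramide (5 mol%), i-Pr2NEt (cat.), CH2Cl2, −78 °C; then aq. NaHCO3/KF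
Reagents that add atoms: none
Why: In this Lewis-base-activated SiCl4 vinylogous Mukaiyama aldol reaction the dienolate should attack through its γ-carbon (C3) and give the E-configured C4=C5 enoate, while the chiral phosphoramide-bound silicon cation shields one face of the ynal and should set C2 as S (catalyst control).

Step 3
Reactants: 5 methyl (2E,5S)-5-hydroxy-3-methyloct-2-en-6-ynoate
Product: 7 (2E,5S,6Z)-7-iodo-3-methylocta-2,6-diene-1,5-diol, via sodium alkenylaluminate 6 (not isolated)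
Conditions: NaAlH2(OCH2CH2OMe)2, THF, 0 °C to 23 °C; then I2, THF, −78 °C to 0 °C
Reagents that add atoms: iodine, II
Why: The aluminium hydride reduces the conjugated ester to the allylic alcohol and, through the C2 alkoxide, adds Al–H trans across the alkyne (alkoxide-directed trans-hydroalumination) to a cyclic alkenylaluminate with aluminium on C10, whose iodinolysis with retention should give the Z-iodide with iodine cis to C2, leaving C2 untouched.

Step 4
Reactants: 7 (2E,5S,6Z)-7-iodo-3-methylocta-2,6-diene-1,5-diol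
Product: 8 (2E,5S,6Z)-5-hydroxy-7-iodo-3-methylocta-2,6-dienal
Conditions: TEMPO (cat.), PhI(OAc)2, CH2Cl2, 23 °C
Reagents that add atoms: none
Why: The oxoammonium (TEMPO) oxidation is selective for the primary allylic alcohol over the more hindered secondary C2 carbinol and stops at the enal without touching the E-olefin geometry.

Step 5
Reactants: 8 (2E,5S,6Z)-5-hydroxy-7-iodo-3-methylocta-2,6-dienal
Product: 9 (2E,5S,6Z)-5-[(tert-butyldimethylsilyl)oxy]-7-iodo-3-methylocta-2,6-dienal
Conditions: TBSCl, imidazole, DMF, 23 °C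
Reagents that add atoms: tert-butyl(chloro)dimethylsilane, CC(C)(C)[Si](C)(C)Cl
Why: Standard imidazole-promoted silylation of the remaining secondary alcohol masks O2 as a TBS ether until the last step.

Step 6
Reactants: 9 (2E,5S,6Z)-5-[(tert-butyldimethylsilyl)oxy]-7-iodo-3-methylocta-2,6-dienal
Product: 10 (3S,4E,7S,8Z)-7-[(tert-butyldimethylsilyl)oxy]-9-iodo-5-methyldeca-1,4,8-trien-3-ol
Conditions: Zn(CH=CH2)2, (−)-3-exo-(dimethylamino)isoborneol (cat.), toluene, 0 °C
Reagents that add atoms: divinylzinc, C=C[Zn]C=C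
Why: In this amino-alcohol-catalysed 1,2-addition of an alkenylzinc reagent to the enal the chiral zinc aminoalkoxide should deliver the vinyl group to one aldehyde face and set C6 (3S here, 6R in the target) under catalyst control, C2 being too remote to interfere.

Step 7
Reactants: 10 (3S,4E,7S,8Z)-7-[(tert-butyldimethylsilyl)oxy]-9-iodo-5-methyldeca-1,4,8-trien-3-ol; 11 2-(bromomethyl)prop-2-enoic acid
Product: 12 (3S,4E,7S,8Z)-7-[(tert-butyldimethylsilyl)oxy]-9-iodo-5-methyldeca-1,4,8-trien-3-yl 2-(bromomethyl)prop-2-enoate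
Conditions: DCC, DMAP (cat.), CH2Cl2, 0 °C
Reagents that add atoms: none
Why: Carbodiimide (Steglich) esterification of the secondary alcohol proceeds with retention at C6 and brings in C11, C12 and C13 with the allylic bromide already in place.

Step 8
Reactants: 12 (3S,4E,7S,8Z)-7-[(tert-butyldimethylsilyl)oxy]-9-iodo-5-methyldeca-1,4,8-trien-3-yl 2-(bromomethyl)prop-2-enoate
Product: 13 (5R)-3-(bromomethyl)-5-[(1E,4S,5Z)-4-[(tert-butyldimethylsilyl)oxy]-6-iodo-2-methylhepta-1,5-dien-1-yl]furan-2(5H)-one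
Conditions: second-generation Grubbs catalyst RuCl2(=CHPh)(H2IMes)(PCy3) (cat.), CH2Cl2, 40 °C
Reagents that add atoms: none
Why: Ring-closing metathesis between the monosubstituted vinyl group and the acrylate methylene closes the five-membered butenolide ring B with loss of ethene, the trisubstituted olefins and the hindered alkenyl iodide not engaging the ruthenium carbene and C6 being unaffected.

Step 9
Reactants: 13 (5R)-3-(bromomethyl)-5-[(1E,4S,5Z)-4-[(tert-butyldimethylsilyl)oxy]-6-iodo-2-methylhepta-1,5-dien-1-yl]furan-2(5H)-one; 14 (tert-butyldimethylsilyloxy)acetaldehyde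
Product: 16 (4R,5R)-4-[(1R)-2-[(tert-butyldimethylsilyl)oxy]-1-hydroxyethyl]-5-[(1E,4S,5Z)-4-[(tert-butyldimethylsilyl)oxy]-6-iodo-2-methylhepta-1,5-dien-1-yl]-3-methylideneoxolan-2-one, via allylzinc bromide 15 (not isolated)
Conditions: Zn dust, THF/sat. aq. NH4Cl, 0 °C to 23 °C
Reagents that add atoms: none
Why: In this Barbier reaction zinc inserts into the allylic C–Br bond and the allylzinc adds to the aldehyde through its γ-carbon C7 (SE2′) on the butenolide face anti to the C6 side chain (C7, trans-lactone) via a chair Zimmerman–Traxler transition state with the aldehyde residue equatorial, which should give the 7,8-anti carbinol (C8) and at the same time creates the α-methylene lactone.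

Step 10
Reactants: 16 (4R,5R)-4-[(1R)-2-[(tert-butyldimethylsilyl)oxy]-1-hydroxyethyl]-5-[(1E,4S,5Z)-4-[(tert-butyldimethylsilyl)oxy]-6-iodo-2-methylhepta-1,5-dien-1-yl]-3-methylideneoxolan-2-one; 17 angelic acid
Product: 19 (1R)-2-[(tert-butyldimethylsilyl)oxy]-1-[(2R,3S)-2-[(1E,4S,5Z)-4-[(tert-butyldimethylsilyl)oxy]-6-iodo-2-methylhepta-1,5-dien-1-yl]-4-methylidene-5-oxooxolan-3-yl]ethyl (2Z)-2-methylbut-2-enoate, via mixed anhydride 18 (not isolated)
Conditions: 2,4,6-trichlorobenzoyl chloride, Et3N, toluene, 23 °C; then 16, 80 °C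
Reagents that add atoms: none
Why: Yamaguchi-type acylation through the mixed anhydride, run without DMAP so that the angeloyl group is transferred without Z-to-E isomerisation, should esterify the hindered C8 hydroxyl with retention of configuration.

Step 11
Reactants: 19 (1R)-2-[(tert-butyldimethylsilyl)oxy]-1-[(2R,3S)-2-[(1E,4S,5Z)-4-[(tert-butyldimethylsilyl)oxy]-6-iodo-2-methylhepta-1,5-dien-1-yl]-4-methylidene-5-oxooxolan-3-yl]ethyl (2Z)-2-methylbut-2-enoate
Product: 20 (1R)-2-hydroxy-1-[(2R,3S)-2-[(1E,4S,5Z)-4-[(tert-butyldimethylsilyl)oxy]-6-iodo-2-methylhepta-1,5-dien-1-yl]-4-methylidene-5-oxooxolan-3-yl]ethyl (2Z)-2-methylbut-2-enoate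
Conditions: HF·pyridine, pyridine, THF, 0 °C
Reagents that add atoms: none
Why: Buffered HF·pyridine desilylation cleaves the unhindered primary TBS ether much faster than the secondary allylic one at C2, and the weakly acidic medium disfavours migration of the angelate to the freed primary hydroxyl.

Step 12
Reactants: 20 (1R)-2-hydroxy-1-[(2R,3S)-2-[(1E,4S,5Z)-4-[(tert-butyldimethylsilyl)oxy]-6-iodo-2-methylhepta-1,5-dien-1-yl]-4-methylidene-5-oxooxolan-3-yl]ethyl (2Z)-2-methylbut-2-enoate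
Product: 21 (1R)-1-[(2R,3S)-2-[(1E,4S,5Z)-4-[(tert-butyldimethylsilyl)oxy]-6-iodo-2-methylhepta-1,5-dien-1-yl]-4-methylidene-5-oxooxolan-3-yl]-2-oxoethyl (2Z)-2-methylbut-2-enoate
Conditions: Dess–Martin periodinane, NaHCO3, CH2Cl2, 0 °C to 23 °C
Reagents that add atoms: none
Why: Dess–Martin oxidation converts the primary alcohol to the C9 aldehyde under buffered neutral conditions that should not epimerise the α-acyloxy centre C8.

Step 13
Reactants: 21 (1R)-1-[(2R,3S)-2-[(1E,4S,5Z)-4-[(tert-butyldimethylsilyl)oxy]-6-iodo-2-methylhepta-1,5-dien-1-yl]-4-methylidene-5-oxooxolan-3-yl]-2-oxoethyl (2Z)-2-methylbut-2-enoate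
Product: 23 (3aS,4R,5RS,6Z,8S,10E,11aR)-8-[(tert-butyldimethylsilyl)oxy]-5-hydroxy-6,10-dimethyl-3-methylidene-2-oxo-2,3,3a,4,5,8,9,11a-octahydrocyclodeca[b]furan-4-yl (2Z)-2-methylbut-2-enoate (both C9 epimers), via alkenylchromium dichloride 22 (not isolated)
Conditions: CrCl2 (excess), NiCl2 (cat.), degassed DMSO, 23 °C, high dilution (slow addition of 21); then H2O
Reagents that add atoms: none
Why: NiCl2 is reduced by CrCl2 to zerovalent nickel, which inserts into the C10–I bond with retention of the Z geometry and passes the alkenyl group to trivalent chromium; the alkenylchromium then adds to the C9 aldehyde. This is the intramolecular Nozaki–Hiyama–Kishi reaction, the closest precedent being its use to close ten-membered germacranolide carbocycles from alkenyl iodide–aldehydes that already carry an α-methylene lactone. The ten-membered ring A is closed in a 10-exo-trig mode, the carbonyl oxygen staying outside the new ring as the C9 hydroxyl. The one new stereocenter, C9, is formed under macrocyclic substrate control only and no selectivity is asked of it, since both epimers of 23 are merged in enone 24 (step 14) and C9 is fixed in step 15. What the step does need is chemoselectivity for the aldehyde and the alkenyl iodide in the presence of the α-methylene lactone, the angelate, an epimerisable α-acyloxy centre and a silyl ether, retention of the Z olefin, and ring closure in preference to oligomerisation. These are secured by the non-basic, carbonyl-selective organochromium reagent, by the configurational stability of alkenylnickel and alkenylchromium species, and by high dilution acting on a chain pre-folded by the cis arrangement of C2 and C10 on the C1=C10 olefin, the E-C4=C5 olefin and the trans-fused lactone ring B.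

Step 14
Reactants: 23 (3aS,4R,5RS,6Z,8S,10E,11aR)-8-[(tert-butyldimethylsilyl)oxy]-5-hydroxy-6,10-dimethyl-3-methylidene-2-oxo-2,3,3a,4,5,8,9,11a-octahydrocyclodeca[b]furan-4-yl (2Z)-2-methylbut-2-enoate (both C9 epimers)
Product: 24 (3aS,4R,6Z,8S,10E,11aR)-8-[(tert-butyldimethylsilyl)oxy]-6,10-dimethyl-3-methylidene-2,5-dioxo-2,3,3a,4,5,8,9,11a-octahydrocyclodeca[b]furan-4-yl (2Z)-2-methylbut-2-enoate
Conditions: Dess–Martin periodinane, NaHCO3, CH2Cl2, 0 °C
Reagents that add atoms: none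
Why: Dess–Martin oxidation of the allylic alcohol merges both C9 epimers into one enone, so that C9 can be set afterwards by hydride approach to a ketone.

Step 15
Reactants: 24 (3aS,4R,6Z,8S,10E,11aR)-8-[(tert-butyldimethylsilyl)oxy]-6,10-dimethyl-3-methylidene-2,5-dioxo-2,3,3a,4,5,8,9,11a-octahydrocyclodeca[b]furan-4-yl (2Z)-2-methylbut-2-enoate
Product: 25 (3aS,4R,5R,6Z,8S,10E,11aR)-8-[(tert-butyldimethylsilyl)oxy]-5-hydroxy-6,10-dimethyl-3-methylidene-2-oxo-2,3,3a,4,5,8,9,11a-octahydrocyclodeca[b]furan-4-yl (2Z)-2-methylbut-2-enoate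
Conditions: NaBH4, CeCl3·7H2O, MeOH, −78 °C
Reagents that add atoms: none
Why: The Luche 1,2-reduction of the enone is expected to follow the polar Felkin–Anh model, hydride adding anti to the C8–O bond of the α-acyloxy centre to give the 8,9-syn (9R) allylic alcohol, while the cerium-modified borohydride at −78 °C should spare the α-methylene lactone and the esters.

Step 16
Reactants: 25 (3aS,4R,5R,6Z,8S,10E,11aR)-8-[(tert-butyldimethylsilyl)oxy]-5-hydroxy-6,10-dimethyl-3-methylidene-2-oxo-2,3,3a,4,5,8,9,11a-octahydrocyclodeca[b]furan-4-yl (2Z)-2-methylbut-2-enoate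
Product: 26 (3aS,4R,5R,6Z,8S,10E,11aR)-5-acetyloxy-8-[(tert-butyldimethylsilyl)oxy]-6,10-dimethyl-3-methylidene-2-oxo-2,3,3a,4,5,8,9,11a-octahydrocyclodeca[b]furan-4-yl (2Z)-2-methylbut-2-enoate
Conditions: Ac2O, pyridine, DMAP (cat.), CH2Cl2, 0 °C
Reagents that add atoms: acetic anhydride, CC(=O)OC(C)=O
Why: DMAP-catalysed acetylation of the secondary allylic alcohol proceeds with retention at C9, and at 0 °C acyl migration between O8 and O9 is not expected.

Step 17
Reactants: 26 (3aS,4R,5R,6Z,8S,10E,11aR)-5-acetyloxy-8-[(tert-butyldimethylsilyl)oxy]-6,10-dimethyl-3-methylidene-2-oxo-2,3,3a,4,5,8,9,11a-octahydrocyclodeca[b]furan-4-yl (2Z)-2-methylbut-2-enoate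
Product: 27 (3aS,4R,5R,6Z,8S,10E,11aR)-5-acetyloxy-8-hydroxy-6,10-dimethyl-3-methylidene-2-oxo-2,3,3a,4,5,8,9,11a-octahydrocyclodeca[b]furan-4-yl (2Z)-2-methylbut-2-enoate
Conditions: HF·pyridine, pyridine, THF, 0 °C to 23 °C
Reagents that add atoms: none
Why: Fluoride-induced desilylation under buffered, weakly acidic conditions should leave the allylic acetate, the angelate and the α-methylene lactone intact and release the target with all five stereocenters in place.

**Compound list**
1 | methyl 3-methylbut-2-enoate | COC(=O)C=C(C)C | starting material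
2 | lithium 1-methoxy-3-methylbuta-1,3-dien-1-olate | [Li+].[O-]C(OC)=CC(C)=C | intermediate (not isolated)
3 | tert-butyl[(1-methoxy-3-methylbuta-1,3-dien-1-yl)oxy]dimethylsilane | C=C(C)C=C(OC)O[Si](C)(C)C(C)(C)C | intermediate
4 | but-2-ynal | CC#CC=O | starting material
5 | methyl (2E,5S)-5-hydroxy-3-methyloct-2-en-6-ynoate | COC(=O)/C=C(\C)C[C@H](O)C#CC | intermediate
6 | sodium alkenylaluminate (cyclic 1,2-oxaluminole ate complex, primary hydroxyl drawn free) | [Na+].COCCO[Al-]1(OCCOC)O[C@@H](C/C(C)=C/CO)C=C1C | intermediate (not isolated)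
7 | (2E,5S,6Z)-7-iodo-3-methylocta-2,6-diene-1,5-diol | OC/C=C(\C)C[C@H](O)/C=C(/C)I | intermediate
8 | (2E,5S,6Z)-5-hydroxy-7-iodo-3-methylocta-2,6-dienal | O=C/C=C(\C)C[C@H](O)/C=C(/C)I | intermediate
9 | (2E,5S,6Z)-5-[(tert-butyldimethylsilyl)oxy]-7-iodo-3-methylocta-2,6-dienal | O=C/C=C(\C)C[C@H](O[Si](C)(C)C(C)(C)C)/C=C(/C)I | intermediate
10 | (3S,4E,7S,8Z)-7-[(tert-butyldimethylsilyl)oxy]-9-iodo-5-methyldeca-1,4,8-trien-3-ol | O[C@@H](C=C)/C=C(\C)C[C@H](O[Si](C)(C)C(C)(C)C)/C=C(/C)I | intermediate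
11 | 2-(bromomethyl)prop-2-enoic acid | C=C(CBr)C(=O)O | starting material
12 | (3S,4E,7S,8Z)-7-[(tert-butyldimethylsilyl)oxy]-9-iodo-5-methyldeca-1,4,8-trien-3-yl 2-(bromomethyl)prop-2-enoate | C=C(CBr)C(=O)O[C@@H](C=C)/C=C(\C)C[C@H](O[Si](C)(C)C(C)(C)C)/C=C(/C)I | intermediate
13 | (5R)-3-(bromomethyl)-5-[(1E,4S,5Z)-4-[(tert-butyldimethylsilyl)oxy]-6-iodo-2-methylhepta-1,5-dien-1-yl]furan-2(5H)-one | O=C1O[C@@H](C=C1CBr)/C=C(\C)C[C@H](O[Si](C)(C)C(C)(C)C)/C=C(/C)I | intermediate
14 | (tert-butyldimethylsilyloxy)acetaldehyde | CC(C)(C)[Si](C)(C)OCC=O | starting material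
15 | allylzinc bromide from 13 (ZnBr in place of Br) | O=C1O[C@@H](C=C1C[Zn]Br)/C=C(\C)C[C@H](O[Si](C)(C)C(C)(C)C)/C=C(/C)I | intermediate (not isolated)
16 | (4R,5R)-4-[(1R)-2-[(tert-butyldimethylsilyl)oxy]-1-hydroxyethyl]-5-[(1E,4S,5Z)-4-[(tert-butyldimethylsilyl)oxy]-6-iodo-2-methylhepta-1,5-dien-1-yl]-3-methylideneoxolan-2-one | C=C1C(=O)O[C@H](/C=C(\C)C[C@H](O[Si](C)(C)C(C)(C)C)/C=C(/C)I)[C@H]1[C@@H](O)CO[Si](C)(C)C(C)(C)C | intermediate
17 | angelic acid, (2Z)-2-methylbut-2-enoic acid | C/C=C(/C)C(=O)O | starting material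
18 | (2Z)-2-methylbut-2-enoic 2,4,6-trichlorobenzoic anhydride | C/C=C(/C)C(=O)OC(=O)c1c(Cl)cc(Cl)cc1Cl | intermediate (not isolated)
19 | (1R)-2-[(tert-butyldimethylsilyl)oxy]-1-[(2R,3S)-2-[(1E,4S,5Z)-4-[(tert-butyldimethylsilyl)oxy]-6-iodo-2-methylhepta-1,5-dien-1-yl]-4-methylidene-5-oxooxolan-3-yl]ethyl (2Z)-2-methylbut-2-enoate | C=C1C(=O)O[C@H](/C=C(\C)C[C@H](O[Si](C)(C)C(C)(C)C)/C=C(/C)I)[C@H]1[C@@H](OC(=O)/C(C)=C\C)CO[Si](C)(C)C(C)(C)C | intermediate
20 | (1R)-2-hydroxy-1-[(2R,3S)-2-[(1E,4S,5Z)-4-[(tert-butyldimethylsilyl)oxy]-6-iodo-2-methylhepta-1,5-dien-1-yl]-4-methylidene-5-oxooxolan-3-yl]ethyl (2Z)-2-methylbut-2-enoate | C=C1C(=O)O[C@H](/C=C(\C)C[C@H](O[Si](C)(C)C(C)(C)C)/C=C(/C)I)[C@H]1[C@@H](OC(=O)/C(C)=C\C)CO | intermediate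
21 | (1R)-1-[(2R,3S)-2-[(1E,4S,5Z)-4-[(tert-butyldimethylsilyl)oxy]-6-iodo-2-methylhepta-1,5-dien-1-yl]-4-methylidene-5-oxooxolan-3-yl]-2-oxoethyl (2Z)-2-methylbut-2-enoate | C=C1C(=O)O[C@H](/C=C(\C)C[C@H](O[Si](C)(C)C(C)(C)C)/C=C(/C)I)[C@H]1[C@@H](OC(=O)/C(C)=C\C)C=O | intermediate
22 | alkenylchromium dichloride from 21 (CrCl2 of trivalent chromium in place of I) | C=C1C(=O)O[C@H](/C=C(\C)C[C@H](O[Si](C)(C)C(C)(C)C)/C=C(/C)[Cr](Cl)Cl)[C@H]1[C@@H](OC(=O)/C(C)=C\C)C=O | intermediate (not isolated)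
23 | (3aS,4R,5RS,6Z,8S,10E,11aR)-8-[(tert-butyldimethylsilyl)oxy]-5-hydroxy-6,10-dimethyl-3-methylidene-2-oxo-2,3,3a,4,5,8,9,11a-octahydrocyclodeca[b]furan-4-yl (2Z)-2-methylbut-2-enoate (C9 epimers) | C=C1C(=O)O[C@@H]2/C=C(\C)C[C@H](O[Si](C)(C)C(C)(C)C)/C=C(/C)C(O)[C@H](OC(=O)/C(C)=C\C)[C@@H]12 | intermediate
24 | (3aS,4R,6Z,8S,10E,11aR)-8-[(tert-butyldimethylsilyl)oxy]-6,10-dimethyl-3-methylidene-2,5-dioxo-2,3,3a,4,5,8,9,11a-octahydrocyclodeca[b]furan-4-yl (2Z)-2-methylbut-2-enoate | C=C1C(=O)O[C@@H]2/C=C(\C)C[C@H](O[Si](C)(C)C(C)(C)C)/C=C(/C)C(=O)[C@H](OC(=O)/C(C)=C\C)[C@@H]12 | intermediate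
25 | (3aS,4R,5R,6Z,8S,10E,11aR)-8-[(tert-butyldimethylsilyl)oxy]-5-hydroxy-6,10-dimethyl-3-methylidene-2-oxo-2,3,3a,4,5,8,9,11a-octahydrocyclodeca[b]furan-4-yl (2Z)-2-methylbut-2-enoate | C=C1C(=O)O[C@@H]2/C=C(\C)C[C@H](O[Si](C)(C)C(C)(C)C)/C=C(/C)[C@@H](O)[C@H](OC(=O)/C(C)=C\C)[C@@H]12 | intermediate
26 | (3aS,4R,5R,6Z,8S,10E,11aR)-5-acetyloxy-8-[(tert-butyldimethylsilyl)oxy]-6,10-dimethyl-3-methylidene-2-oxo-2,3,3a,4,5,8,9,11a-octahydrocyclodeca[b]furan-4-yl (2Z)-2-methylbut-2-enoate | C=C1C(=O)O[C@@H]2/C=C(\C)C[C@H](O[Si](C)(C)C(C)(C)C)/C=C(/C)[C@@H](OC(C)=O)[C@H](OC(=O)/C(C)=C\C)[C@@H]12 | intermediate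
27 | (3aS,4R,5R,6Z,8S,10E,11aR)-5-acetyloxy-8-hydroxy-6,10-dimethyl-3-methylidene-2-oxo-2,3,3a,4,5,8,9,11a-octahydrocyclodeca[b]furan-4-yl (2Z)-2-methylbut-2-enoate | C=C1C(=O)O[C@@H]2/C=C(\C)C[C@H](O)/C=C(/C)[C@@H](OC(C)=O)[C@H](OC(=O)/C(C)=C\C)[C@@H]12 | target

**Step count and risks**
Total step count: 17. Longest linear sequence: 17 steps (1 to 27); compounds 4, 11, 14 and 17 are bought.

Steps most likely to fail:

1. Step 13 (ring closure). The alkenylmetal may be protonated or may add to a second molecule before the strained Z,E-cyclodecadiene ring closes. The fallback closes the same C9–C10 bond acylatively, at the ketone oxidation level, and sets out from 21. Pinnick oxidation (NaClO2, NaH2PO4, 2-methyl-2-butene, t-BuOH/H2O) would give the carboxylic acid F1. Thioesterification (PhSH, DCC, cat. DMAP) would give the S-phenyl thioester F2. Iodine–tin exchange ((Me3Sn)2, Pd(PPh3)4, toluene, 80 °C) would give the alkenylstannane F3. An intramolecular Liebeskind–Srogl thioester–stannane coupling (Pd2(dba)3, tri(2-furyl)phosphine, copper diphenylphosphinate CuO2PPh2, THF, high dilution) should then give enone 24, where the route is rejoined with steps 13 and 14 bypassed.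

2. Step 9 (Barbier addition). Facial selectivity at the aldehyde carbon (C8) may be poor or reversed. The fallback sets out from 13, uses the same zinc-mediated addition, and takes the C8-epimeric carbinol F4 forward instead of discarding it. Mitsunobu esterification of F4 with angelic acid 17 (PPh3, DIAD, toluene, 0 °C) would install the angelate by SN2 displacement with inversion at C8 and rejoin the route at 19, with step 10 bypassed for this epimer. A mixture of 16 and F4 would thus converge on 19 by the two esterification modes.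

3. Step 15 (ketone reduction). The conformation of the ten-membered ring may override Felkin–Anh control and direct hydride to the other face of the C9 ketone. The fallback sets out from 24: the 9S alcohol F5 obtained from the reduction would be treated with acetic acid, PPh3 and DIAD (Mitsunobu inversion) to give acetate 26 with inversion at C9, rejoining the route at 26 with step 16 bypassed.

Further compounds
F1 | step 13 | (2R)-2-{[(2Z)-2-methylbut-2-enoyl]oxy}-2-[(2R,3S)-2-[(1E,4S,5Z)-4-[(tert-butyldimethylsilyl)oxy]-6-iodo-2-methylhepta-1,5-dien-1-yl]-4-methylidene-5-oxooxolan-3-yl]acetic acid | C=C1C(=O)O[C@H](/C=C(\C)C[C@H](O[Si](C)(C)C(C)(C)C)/C=C(/C)I)[C@H]1[C@@H](OC(=O)/C(C)=C\C)C(=O)O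
F2 | step 13 | S-phenyl (2R)-2-{[(2Z)-2-methylbut-2-enoyl]oxy}-2-[(2R,3S)-2-[(1E,4S,5Z)-4-[(tert-butyldimethylsilyl)oxy]-6-iodo-2-methylhepta-1,5-dien-1-yl]-4-methylidene-5-oxooxolan-3-yl]ethanethioate | C=C1C(=O)O[C@H](/C=C(\C)C[C@H](O[Si](C)(C)C(C)(C)C)/C=C(/C)I)[C@H]1[C@@H](OC(=O)/C(C)=C\C)C(=O)Sc1ccccc1
F3 | step 13 | S-phenyl (2R)-2-{[(2Z)-2-methylbut-2-enoyl]oxy}-2-[(2R,3S)-2-[(1E,4S,5Z)-4-[(tert-butyldimethylsilyl)oxy]-2-methyl-6-(trimethylstannyl)hepta-1,5-dien-1-yl]-4-methylidene-5-oxooxolan-3-yl]ethanethioate | C=C1C(=O)O[C@H](/C=C(\C)C[C@H](O[Si](C)(C)C(C)(C)C)/C=C(/C)[Sn](C)(C)C)[C@H]1[C@@H](OC(=O)/C(C)=C\C)C(=O)Sc1ccccc1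
F4 | step 9 | (4R,5R)-4-[(1S)-2-[(tert-butyldimethylsilyl)oxy]-1-hydroxyethyl]-5-[(1E,4S,5Z)-4-[(tert-butyldimethylsilyl)oxy]-6-iodo-2-methylhepta-1,5-dien-1-yl]-3-methylideneoxolan-2-one | C=C1C(=O)O[C@H](/C=C(\C)C[C@H](O[Si](C)(C)C(C)(C)C)/C=C(/C)I)[C@H]1[C@H](O)CO[Si](C)(C)C(C)(C)C
F5 | step 15 | (3aS,4R,5S,6Z,8S,10E,11aR)-8-[(tert-butyldimethylsilyl)oxy]-5-hydroxy-6,10-dimethyl-3-methylidene-2-oxo-2,3,3a,4,5,8,9,11a-octahydrocyclodeca[b]furan-4-yl (2Z)-2-methylbut-2-enoate | C=C1C(=O)O[C@@H]2/C=C(\C)C[C@H](O[Si](C)(C)C(C)(C)C)/C=C(/C)[C@H](O)[C@H](OC(=O)/C(C)=C\C)[C@@H]12
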